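1. I wanted to cut the precatalyst from 5 mol% to 0.5 mol% in the next run, but first had to decide what rate I could give up.

all flasks: precatalyst 5 mol%

| charge | left-handed substrate | right-handed substrate | reagent | remark |
|---|---|---|---|---|
| oak | 1.0 × 10⁻⁴ M | 1.0 × 10⁻⁴ M | 1 equiv | run made earlier |
| ash | 4.0 × 10⁻⁴ M | 4.0 × 10⁻⁴ M | 1 equiv | run made earlier |
| alder | 2.0 × 10⁻⁴ M | 2.0 × 10⁻⁴ M | 2 equiv | run made earlier |
| flask | 2.0 × 10⁻⁴ M | 2.0 × 10⁻⁴ M | 1.00 equiv |  |

- oak (time / min: left-handed product / %, left-handed substrate / %): 0.417: 0.8, 49.3; 0.833: 0.6, 50.0; 2.00: 3.6, 44.5; 5.00: 16.9, 34.3
- ash (time / min: left-handed product / %, left-handed substrate / %): 0.417: 3.4, 46.5; 0.833: 10.4, 39.8; 2.00: 30.1, 20.5; 5.00: 40.6, 9.1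
- alder (time / min: left-handed product / %, left-handed substrate / %): 0.417: 1.7, 47.2; 0.833: 7.1, 44.7; 2.00: 23.8, 25.6; 5.00: 46.5, 4.7

(standard deviation of a reading: 1 percentage point)

- catalyst is single-handed; left-handed substrate and right-handed substrate are mirror images of each other, charged as a racemate, each of them at the stated concentration
- the numbers in the tables scatter by 1 percentage point (one standard deviation)
2. The oak run showed an induction period. Between 2.00 min and 5.00 min, left-handed product rose by a factor of 4.69, faster than time, which rose by 2.50. I read this as catalyst growing out of precatalyst.
3. My reckoning was that, early on, catalyst grows in proportion to the load and to time, so the product formed goes as load times time squared. A fixed conversion is then reached at a time proportional to one over the square root of the load, and the rate there goes as the square root of the load.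
4. That gave the load factor, the square root of the new load over the old: 0.316. The low load should therefore give about a third of the rate, and take 3.16 times as long to reach the same conversion.
5. Assuming the rate is first order in reagent, the same rule gave 1.41 for doubling the reagent. I kept the flask at 1.00 equiv and 5 mol% to test this.

- factor on the rate of making left-handed product when 5.0 % of the left-handed substrate and right-handed substrate together are converted if reagent is charged twice over
- factor on the rate when 5.0 % of the left-handed substrate and right-handed substrate together are converted if precatalyst is charged at 0.5 mol% instead

6. The forecast gave 1.5 and 0.29. It used the same square-root rule, but took its reagent dependence from the alder and oak runs instead of my assumed first order, and it set the precatalyst factor lower than my load factor on the ground that “activation nears completion during the longer time needed”.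

7. The flask gave 1.50 and 0.274, the second lower than my load factor. The flask reached the conversion asked about at 0.969 min, so dividing by the load factor puts the low-load flask there at about 3.07 min. Catalyst in the flask stood at 11.2 % after 0.600 min. Straight-line growth from there gives 56.0 % after 3.00 min, but the flask held 44.8 %.

    reagent + catalyst + left-handed substrate → catalyst + left-handed product (k = 9.40 × 10⁶ /M²/s)
    reagent + catalyst + right-handed substrate → catalyst + right-handed product (k = 1.10 × 10⁶ /M²/s)
    precatalyst → catalyst (k = 0.00330 /s)

The numbers in the tables were generated by integration with made-up constants.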